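## Retrosynthetic overview

1. Numbering (indene type): ring A is the cyclohexene C3a–C4–C5–C6–C7–C7a, ring B the cyclopentanone C1–C2–C3–C3a–C7a. The plan rests on the quaternary C4 of ring A (CO2H and ethyl) lying next to the ring-fusion carbon C3a, whose hydrogen is cis to the carboxyl, with C6=C7 on the far side of ring A. A carboxyl-bearing ring carbon beside a CH is the imprint of a Favorskii contraction.
2. Target 36 ⇐ acid ketal 35 ⇐ methyl ester ketal 34 ⇐ (break C3a–C4 and put the carboxyl carbon back between them as a ring ketone) trans-fused α-bromo hydroazulenone 30 + NaOMe.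
3. 30 ⇐ intramolecular (4+3) cycloaddition of the bromo-oxyallyl cation 29 (C4–C(O)–C3a) onto the (E,E)-diene C5=C6–C7=C7a of dibromo ketone 28; bonds C4–C5 and C3a–C7a.
4. 28 ⇐ aldehyde 24 + 1,1-dibromopropane; the triene ⇐ two Wittig homologations and one Horner–Wadsworth–Emmons reaction on aldehyde 14; the anti C1/C3 dimethyl ketal ⇐ pentan-3-one by double RAMP-hydrazone alkylation.
5. Ring order: ring B and the seven-membered carbocycle together (step 15), then ring A by contraction (step 16).

Key step: step 16

Remark: 30 is drawn as the trans-fused C3a epimer that the extended cycloaddition transition state should give; C3a becomes the enolate carbon in step 16, so a cis-fused epimer would feed the same enolate 32. Carbinol 27 is used as both epimers because that centre is oxidised in step 14.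

## Route

Step 1
Reactants: 1 pentan-3-one; 2 RAMP, (R)-1-amino-2-(methoxymethyl)pyrrolidine
Product: 3 pentan-3-one RAMP hydrazone
Conditions: neat, 60 °C
Reagents that add atoms: RAMP, COC[C@H]1CCCN1N
Why: Hydrazone formation from a ketone and an N-amino pyrrolidine needs no catalyst and attaches the auxiliary that directs both alkylations.

Step 2
Reactants: 3 pentan-3-one RAMP hydrazone; 4 benzyl chloromethyl ether
Product: 6 RAMP hydrazone of (R)-1-(benzyloxy)-2-methylpentan-3-one, via lithium azaenolate of the pentanone hydrazone 5 (not isolated)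
Conditions: LiN(iPr)2, THF, 0 °C; then 4, −100 °C → rt
Reagents that add atoms: benzyl chloromethyl ether, ClCOCc1ccccc1
Why: RAMP-hydrazone alkylation, in which the chelated lithium azaenolate is attacked on the face left open by the auxiliary, sets C1 (R in the derived ketone, the mirror image of the outcome in the SAMP series).

Step 3
Reactants: 6 RAMP hydrazone of (R)-1-(benzyloxy)-2-methylpentan-3-one; 7 tert-butyl bromoacetate
Product: 9 RAMP hydrazone of tert-butyl (3R,5R)-6-(benzyloxy)-3,5-dimethyl-4-oxohexanoate, via lithium azaenolate of the monoalkylated hydrazone 8 (not isolated)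
Conditions: LiN(iPr)2, THF, 0 °C; then 7, −100 °C → −20 °C
Reagents that add atoms: tert-butyl bromoacetate, CC(C)(C)OC(=O)CBr
Why: A second RAMP-hydrazone alkylation at the remaining α-methylene is again auxiliary-controlled and therefore sets C3 anti to C1; the ester arm is introduced last because its α-protons would otherwise be removed first.

Step 4
Reactants: 9 RAMP hydrazone of tert-butyl (3R,5R)-6-(benzyloxy)-3,5-dimethyl-4-oxohexanoate
Product: 10 tert-butyl (3R,5R)-6-(benzyloxy)-3,5-dimethyl-4-oxohexanoate
Conditions: sat. aq. oxalic acid, Et2O, rt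
Reagents that add atoms: water, O
Why: Two-phase hydrolytic hydrazone cleavage with oxalic acid is mild enough to keep both α-stereocentres and the tert-butyl ester and returns the auxiliary.

Step 5
Reactants: 10 tert-butyl (3R,5R)-6-(benzyloxy)-3,5-dimethyl-4-oxohexanoate; 11 1,2-bis(trimethylsilyloxy)ethane
Product: 12 tert-butyl (3R)-3-{2-[(2R)-1-(benzyloxy)propan-2-yl]-1,3-dioxolan-2-yl}butanoate
Conditions: Me3SiOTf (cat.), CH2Cl2, −78 → −20 °C; pyridine
Reagents that add atoms: 1,2-bis(trimethylsilyloxy)ethane, C[Si](C)(C)OCCO[Si](C)(C)C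
Why: Silyl-triflate-catalysed ketalisation with the bis-silyl ether of ethylene glycol, driven by formation of hexamethyldisiloxane, converts hindered ketones at low temperature without enolisation, so C1 and C3 are kept and C2 is masked before any β,γ-unsaturation exists.

Step 6
Reactants: 12 tert-butyl (3R)-3-{2-[(2R)-1-(benzyloxy)propan-2-yl]-1,3-dioxolan-2-yl}butanoate
Product: 13 tert-butyl (3R)-3-{2-[(2R)-1-hydroxypropan-2-yl]-1,3-dioxolan-2-yl}butanoate
Conditions: H2 (1 atm), Pd/C, EtOAc, rt
Reagents that add atoms: none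
Why: Hydrogenolysis of the benzyl ether in a neutral solvent leaves the dioxolane and the tert-butyl ester untouched.

Step 7
Reactants: 13 tert-butyl (3R)-3-{2-[(2R)-1-hydroxypropan-2-yl]-1,3-dioxolan-2-yl}butanoate
Product: 14 tert-butyl (3R)-3-{2-[(2R)-1-oxopropan-2-yl]-1,3-dioxolan-2-yl}butanoate
Conditions: Dess–Martin periodinane, pyridine, CH2Cl2, 0 °C → rt
Reagents that add atoms: none
Why: Buffered Dess–Martin oxidation gives the α-branched aldehyde (C7a) without epimerising C1, and the neighbouring ketal carbon offers no β-leaving group.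

Step 8
Reactants: 15 propyltriphenylphosphonium bromide; 16 ethyl formate
Product: 18 2-(triphenylphosphoranylidene)butanal, via propylidenetriphenylphosphorane 17 (not isolated)
Conditions: KOtBu, THF, 0 °C; then 16, 0 °C → rt
Reagents that add atoms: ethyl formate, CCOC=O
Why: C-formylation of a non-stabilised phosphorus ylide by a formate ester gives the stabilised α-formyl ylide used for two-carbon Wittig homologation.

Step 9
Reactants: 14 tert-butyl (3R)-3-{2-[(2R)-1-oxopropan-2-yl]-1,3-dioxolan-2-yl}butanoate; 18 2-(triphenylphosphoranylidene)butanal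
Product: 19 (E)-2-ethyl enal (C7a=C7 in place)
Conditions: toluene, 90 °C
Reagents that add atoms: 2-(triphenylphosphoranylidene)butanal, CCC(C=O)=P(c1ccccc1)(c1ccccc1)c1ccccc1
Why: Wittig olefination with a stabilised α-substituted ylide is E-selective, placing C1 trans to the formyl carbon, and its neutral conditions spare the C1 stereocentre.

Step 10
Reactants: 19 (E)-2-ethyl enal; 18 2-(triphenylphosphoranylidene)butanal
Product: 20 (E,E)-2,4-diethyl dienal (C7a=C7 and C6=C5 in place)
Conditions: toluene, 110 °C
Reagents that add atoms: 2-(triphenylphosphoranylidene)butanal, CCC(C=O)=P(c1ccccc1)(c1ccccc1)c1ccccc1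
Why: A second Wittig homologation with the same stabilised ylide gives the E-configured C5=C6 bond, and the more conjugated, more hindered dienal product reacts further only slowly.

Step 11
Reactants: 20 (E,E)-2,4-diethyl dienal; 21 diethyl benzylphosphonate
Product: 23 all-E triene tert-butyl ester, via sodium benzylphosphonate carbanion 22 (not isolated)
Conditions: NaH, THF, 0 °C; then 20, 0 °C → rt
Reagents that add atoms: diethyl benzylphosphonate, CCOP(=O)(Cc1ccccc1)OCC
Why: Horner–Wadsworth–Emmons olefination with a benzylphosphonate anion gives the (E)-styryl double bond, and the dienal has no α-hydrogen to lose.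

Step 12
Reactants: 23 all-E triene tert-butyl ester
Product: 24 triene aldehyde (C3–CH2–CHO)
Conditions: iBu2AlH (1.1 equiv), toluene, −78 °C; aq. potassium sodium tartrate
Reagents that add atoms: none
Why: Partial reduction of an ester by iBu2AlH stops at the aluminium hemiacetal, here stabilised by the bulky tert-butoxy group and by chelation to a dioxolane oxygen, which collapses to the aldehyde only on work-up.

Step 13
Reactants: 24 triene aldehyde; 25 1,1-dibromopropane
Product: 27 dibromo carbinol (both epimers), via 1,1-dibromopropyllithium 26 (not isolated)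
Conditions: LiN(iPr)2, THF/Et2O, −100 °C; then 24; AcOH, −100 °C
Reagents that add atoms: 1,1-dibromopropane, CCC(Br)Br
Why: 1,2-Addition of an α,α-dibromoalkyllithium carbenoid to an aldehyde installs the Et–CBr2 unit, and the cold acidic quench keeps the alkoxide from closing to a bromo epoxide; the new carbinol centre is uncontrolled and is removed in step 14.

Step 14
Reactants: 27 dibromo carbinol
Product: 28 α,α-dibromo ketone
Conditions: Dess–Martin periodinane, pyridine, CH2Cl2, 0 °C → rt
Reagents that add atoms: none
Why: Dess–Martin oxidation converts hindered α,α-dihalo carbinols to the ketones under neutral conditions that spare the triene, the ketal and the base-sensitive product.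

Step 15
Reactants: 28 α,α-dibromo ketone
Product: 30 trans-fused bromo hydroazulenone ketal, via bromo-oxyallyl zwitterion 29 (not isolated)
Conditions: Et3N (3 equiv), CF3CH2OH, 0.01 M, 0 °C
Reagents that add atoms: none
Why: Intramolecular (4+3) cycloaddition of an oxyallyl cation: the amine enolises the activated C3a methylene and the ionising fluoroalcohol expels one bromide to give 29, which adds across the tethered (E,E)-diene (ring B through the three-atom tether, the seven-membered ring through C3a–C7a and C4–C5); 1,3-allylic strain at C1 and C3 puts both methyl groups anti to the forming bonds, which fixes C7a and, through suprafacial addition to the (E,E)-diene, C5, and favours the extended trans-fused transition state, in which the bromine lying inside the ethyl-outside cation ends cis to the styryl group at C4.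

Step 16
Reactants: 30 trans-fused bromo hydroazulenone ketal; 31 sodium methoxide
Product: 34 norspiculoic acid A methyl ester C2 ethylene ketal, via sodium C3a enolate 32 (not isolated), via C3a–C4 cyclopropanone 33 (not isolated)
Conditions: NaOMe (4 equiv), Et2O, 0 °C → rt
Reagents that add atoms: sodium methoxide, [Na+].[O-]C
Why: Methoxide removes the axial H3a of 30, the C3a enolate 32 displaces the axial C4 bromide from the rear (3-exo-tet; at the ionised extreme, disrotatory closure of the oxyallyl cation) to give cyclopropanone 33, methoxide adds to its carbonyl and the hemiketal anion cleaves the C(O)–C3a bond with protonation of C3a under retention, so the former ketone carbon leaves as the C4 ester and C6=C7 is untouched. The closest known reaction is the Favorskii rearrangement of α-halo cycloalkanones carrying a tertiary halide, including its use on (4+3) cycloadducts. Ring A is closed by the new C3a–C4 bond (3-exo-tet to the cyclopropanone, whose six-membered ring is ring A once the carbonyl bridge is cut out of the seven-membered ring). C4 is set by inversion at the bromide carbon, which leaves the ester cis to the C5 styryl group and the two ethyl groups cis, and C3a is set by the retentive protonation, which puts H3a on the face of the former carbonyl bridge, cis to the ester and anti to H7a. The step needs closure anti to bromine and opening toward C3a: the trans ring fusion locks the seven-membered ring in the chair where C4–Br and C3a–H are both axial and syn, so enolisation and rear-side closure are aligned without prior ionisation, whereas the opening cannot rest on carbanion substitution because C3a and C4 are both fully substituted in 33, and it is expected to go toward C3a because in ether the sodium ion is held under C3a by the dioxolane oxygen syn to the bridge and because a proton reaches C4, next to quaternary C5, less easily.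

Step 17
Reactants: 34 norspiculoic acid A methyl ester C2 ethylene ketal
Product: 35 norspiculoic acid A C2 ethylene ketal
Conditions: LiI, pyridine, reflux; then aq. HCl to pH 3, 0 °C
Reagents that add atoms: none
Why: Nucleophilic demethylation by iodide at the methyl carbon avoids attack at the carbonyl flanked by two quaternary centres, and the ketal keeps C1 and C3 non-enolisable.

Step 18
Reactants: 35 norspiculoic acid A C2 ethylene ketal
Product: 36 norspiculoic acid A
Conditions: 1 M aq. HCl, THF, rt
Reagents that add atoms: water, O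
Why: Acid-catalysed ketal hydrolysis frees the C2 ketone, and C1 and C3 are not at risk because each methyl already lies pseudo-equatorial and cis to its neighbouring ring-fusion hydrogen, the more stable arrangement.

## Compound list

1 | pentan-3-one | CCC(=O)CC | starting material
2 | RAMP, (R)-1-amino-2-(methoxymethyl)pyrrolidine | COC[C@H]1CCCN1N | starting material
3 | pentan-3-one RAMP hydrazone | CCC(CC)=NN1CCC[C@@H]1COC | intermediate
4 | benzyl chloromethyl ether | ClCOCc1ccccc1 | starting material
5 | lithium azaenolate of the pentanone hydrazone (formed in the flask) | [Li+].CC=C(CC)[N-]N1CCC[C@@H]1COC | intermediate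
6 | RAMP hydrazone of (R)-1-(benzyloxy)-2-methylpentan-3-one (C=N geometry not defined) | c1ccccc1COC[C@@H](C)C(CC)=NN1CCC[C@@H]1COC | intermediate
7 | tert-butyl bromoacetate | CC(C)(C)OC(=O)CBr | starting material
8 | lithium azaenolate of the monoalkylated hydrazone (formed in the flask) | [Li+].c1ccccc1COC[C@@H](C)C(=CC)[N-]N1CCC[C@@H]1COC | intermediate
9 | RAMP hydrazone of tert-butyl (3R,5R)-6-(benzyloxy)-3,5-dimethyl-4-oxohexanoate | c1ccccc1COC[C@@H](C)C(=NN1CCC[C@@H]1COC)[C@H](C)CC(=O)OC(C)(C)C | intermediate
10 | tert-butyl (3R,5R)-6-(benzyloxy)-3,5-dimethyl-4-oxohexanoate | c1ccccc1COC[C@@H](C)C(=O)[C@H](C)CC(=O)OC(C)(C)C | intermediate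
11 | 1,2-bis(trimethylsilyloxy)ethane | C[Si](C)(C)OCCO[Si](C)(C)C | starting material
12 | tert-butyl (3R)-3-{2-[(2R)-1-(benzyloxy)propan-2-yl]-1,3-dioxolan-2-yl}butanoate | c1ccccc1COC[C@@H](C)C1(OCCO1)[C@H](C)CC(=O)OC(C)(C)C | intermediate
13 | tert-butyl (3R)-3-{2-[(2R)-1-hydroxypropan-2-yl]-1,3-dioxolan-2-yl}butanoate | OC[C@@H](C)C1(OCCO1)[C@H](C)CC(=O)OC(C)(C)C | intermediate
14 | tert-butyl (3R)-3-{2-[(2R)-1-oxopropan-2-yl]-1,3-dioxolan-2-yl}butanoate | O=C[C@@H](C)C1(OCCO1)[C@H](C)CC(=O)OC(C)(C)C | intermediate
15 | propyltriphenylphosphonium bromide | CCC[P+](c1ccccc1)(c1ccccc1)c1ccccc1.[Br-] | starting material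
16 | ethyl formate | CCOC=O | starting material
17 | propylidenetriphenylphosphorane (formed in the flask) | CCC=P(c1ccccc1)(c1ccccc1)c1ccccc1 | intermediate
18 | 2-(triphenylphosphoranylidene)butanal | CCC(C=O)=P(c1ccccc1)(c1ccccc1)c1ccccc1 | intermediate
19 | tert-butyl (3R)-3-{2-[(2R,3E)-4-formylhex-3-en-2-yl]-1,3-dioxolan-2-yl}butanoate | O=C/C(CC)=C/[C@@H](C)C1(OCCO1)[C@H](C)CC(=O)OC(C)(C)C | intermediate
20 | tert-butyl (3R)-3-{2-[(2R,3E,5E)-4-ethyl-6-formylocta-3,5-dien-2-yl]-1,3-dioxolan-2-yl}butanoate | O=C/C(CC)=C/C(CC)=C/[C@@H](C)C1(OCCO1)[C@H](C)CC(=O)OC(C)(C)C | intermediate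
21 | diethyl benzylphosphonate | CCOP(=O)(Cc1ccccc1)OCC | starting material
22 | sodium benzylphosphonate carbanion (formed in the flask) | [Na+].CCOP(=O)([CH-]c1ccccc1)OCC | intermediate
23 | tert-butyl (3R)-3-{2-[(2R,3E,5E,7E)-4,6-diethyl-8-phenylocta-3,5,7-trien-2-yl]-1,3-dioxolan-2-yl}butanoate | c1ccccc1/C=C/C(CC)=C/C(CC)=C/[C@@H](C)C1(OCCO1)[C@H](C)CC(=O)OC(C)(C)C | intermediate
24 | (3R)-3-{2-[(2R,3E,5E,7E)-4,6-diethyl-8-phenylocta-3,5,7-trien-2-yl]-1,3-dioxolan-2-yl}butanal | c1ccccc1/C=C/C(CC)=C/C(CC)=C/[C@@H](C)C1(OCCO1)[C@H](C)CC=O | intermediate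
25 | 1,1-dibromopropane | CCC(Br)Br | starting material
26 | 1,1-dibromopropyllithium (formed in the flask) | [Li]C(Br)(Br)CC | intermediate
27 | (6R)-3,3-dibromo-6-{2-[(2R,3E,5E,7E)-4,6-diethyl-8-phenylocta-3,5,7-trien-2-yl]-1,3-dioxolan-2-yl}heptan-4-ol (both C4 epimers) | c1ccccc1/C=C/C(CC)=C/C(CC)=C/[C@@H](C)C1(OCCO1)[C@H](C)CC(O)C(Br)(Br)CC | intermediate
28 | (6R)-3,3-dibromo-6-{2-[(2R,3E,5E,7E)-4,6-diethyl-8-phenylocta-3,5,7-trien-2-yl]-1,3-dioxolan-2-yl}heptan-4-one | c1ccccc1/C=C/C(CC)=C/C(CC)=C/[C@@H](C)C1(OCCO1)[C@H](C)CC(=O)C(Br)(Br)CC | intermediate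
29 | bromo-oxyallyl zwitterion from 28 (formed in the flask; one resonance form) | c1ccccc1/C=C/C(CC)=C/C(CC)=C/[C@@H](C)C1(OCCO1)[C@H](C)C=C([O-])[C+](Br)CC | intermediate
30 | trans-fused bromo hydroazulenone ketal (seven-membered ring C4(Br)(Et)–C5(styryl)(Et)–C6=C7(Et)–C7a–C3a–C(=O); ring B with C1-Me, C2 dioxolane, C3-Me; Br cis to styryl, H3a anti to H7a, each methyl cis to its neighbouring ring-fusion H) | CCC1=C[C@](/C=C/c2ccccc2)(CC)[C@@](CC)(Br)C(=O)[C@H]2[C@H]1[C@@H](C)C3(OCCO3)[C@@H]2C | intermediate
31 | sodium methoxide | [Na+].[O-]C | starting material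
32 | sodium C3a enolate of 30 (formed in the flask) | [Na+].CCC1=C[C@](/C=C/c2ccccc2)(CC)[C@@](CC)(Br)C([O-])=C2[C@H]1[C@@H](C)C3(OCCO3)[C@@H]2C | intermediate
33 | C3a–C4 cyclopropanone (formed in the flask; carbonyl bridge on the ring A face syn to styryl and anti to H7a) | CCC1=C[C@](/C=C/c2ccccc2)(CC)[C@@]3(CC)C(=O)[C@@]32[C@H]1[C@@H](C)C4(OCCO4)[C@@H]2C | intermediate
34 | norspiculoic acid A methyl ester C2 ethylene ketal | CCC1=C[C@](/C=C/c2ccccc2)(CC)[C@@](CC)(C(=O)OC)[C@H]2[C@H]1[C@@H](C)C3(OCCO3)[C@@H]2C | intermediate
35 | norspiculoic acid A C2 ethylene ketal | CCC1=C[C@](/C=C/c2ccccc2)(CC)[C@@](CC)(C(=O)O)[C@H]2[C@H]1[C@@H](C)C3(OCCO3)[C@@H]2C | intermediate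
36 | norspiculoic acid A | CCC1=C[C@](/C=C/c2ccccc2)(CC)[C@@](CC)(C(=O)O)[C@H]2[C@H]1[C@@H](C)C(=O)[C@@H]2C | target

## Step count and risks

Total step count: 18 (17 on the main line plus the preparation of ylide 18 in step 8). Longest linear sequence: 17 steps (steps 1–7 and 9–18).

The three steps most likely to fail:

1. Step 16 (key step). The cyclopropanone hemiketal may open toward C4 instead of C3a, because both ring carbons are fully substituted, which would leave the ester on C3a. Methoxide may also remove HBr across C4 and its ethyl group before the ring closes. Fallback: it sets out from 23 and comes back at 35. The tert-butyl ester enolate of 23 (LiN(iPr)2, THF, −78 °C) is oxidised with 3-phenyl-2-(phenylsulfonyl)oxaziridine to the α-hydroxy ester F1. LiAlH4 reduces it to the 1,2-diol F2, and NaIO4 cleaves this to the one-carbon-shorter aldehyde F3, in which C3a is the formyl carbon. A Horner–Wadsworth–Emmons reaction with triethyl 2-phosphonobutanoate (NaH, THF) gives the (E)-2-ethyl enoate F4, and LiOH hydrolysis gives the tetraene acid F5. Heating F5 in toluene at 110 °C should close rings A and B together by an intramolecular Diels–Alder reaction of the (E)-2-ethylacrylic acid unit onto the same (E,E)-diene. The dienophile geometry then places the carboxyl on C4 cis to H3a, and 35 results without any cyclopropanone.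

2. Step 15. The cation may be captured by the fluoroalcohol. After the first bond has formed, the second may close at C7 or on oxygen instead of at C5. The choice of which C4 substituent lies inside the cation may be poorly controlled, so that bromine ends trans to the styryl group. Fallback: it sets out from 28 and comes back at 30. Silylation of 28 (tBuMe2SiOTf, Et3N, CH2Cl2, −78 °C) gives the (Z)-silyl enol ether F6, a 2-silyloxy allylic dibromide. AgBF4 in CH2Cl2 at −78 °C then removes one bromide to give the covalent 2-silyloxy-1-bromoallyl cation. In this non-nucleophilic medium it should undergo the same intramolecular (4+3) cycloaddition, and loss of the silyl group gives 30.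

3. Step 13. The carbenoid may undergo α-elimination before it adds, or it may act as a base and enolise the aldehyde. Fallback: it sets out from 24 and comes back at 28. PrMgBr adds to 24 to give the secondary alcohol F7, and Dess–Martin oxidation gives the propyl ketone F8. Kinetic deprotonation with LiN(iPr)2 at the less hindered propyl α-methylene, followed by N-bromosuccinimide, gives the α-bromo ketone F9. A second deprotonation at the more acidic CHBr position (LiN(SiMe3)2, −78 °C) and bromination with CBr4 gives 28.

## Further compounds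

F1 | step 16 | tert-butyl (3R)-2-hydroxy-3-{2-[(2R,3E,5E,7E)-4,6-diethyl-8-phenylocta-3,5,7-trien-2-yl]-1,3-dioxolan-2-yl}butanoate (both C2 epimers) | c1ccccc1/C=C/C(CC)=C/C(CC)=C/[C@@H](C)C1(OCCO1)[C@H](C)C(O)C(=O)OC(C)(C)C
F2 | step 16 | (3R)-3-{2-[(2R,3E,5E,7E)-4,6-diethyl-8-phenylocta-3,5,7-trien-2-yl]-1,3-dioxolan-2-yl}butane-1,2-diol (both C2 epimers) | c1ccccc1/C=C/C(CC)=C/C(CC)=C/[C@@H](C)C1(OCCO1)[C@H](C)C(O)CO
F3 | step 16 | (2R)-2-{2-[(2R,3E,5E,7E)-4,6-diethyl-8-phenylocta-3,5,7-trien-2-yl]-1,3-dioxolan-2-yl}propanal | c1ccccc1/C=C/C(CC)=C/C(CC)=C/[C@@H](C)C1(OCCO1)[C@H](C)C=O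
F4 | step 16 | ethyl (2E,4R)-2-ethyl-4-{2-[(2R,3E,5E,7E)-4,6-diethyl-8-phenylocta-3,5,7-trien-2-yl]-1,3-dioxolan-2-yl}pent-2-enoate | c1ccccc1/C=C/C(CC)=C/C(CC)=C/[C@@H](C)C1(OCCO1)[C@H](C)/C=C(\CC)C(=O)OCC
F5 | step 16 | (2E,4R)-2-ethyl-4-{2-[(2R,3E,5E,7E)-4,6-diethyl-8-phenylocta-3,5,7-trien-2-yl]-1,3-dioxolan-2-yl}pent-2-enoic acid | c1ccccc1/C=C/C(CC)=C/C(CC)=C/[C@@H](C)C1(OCCO1)[C@H](C)/C=C(\CC)C(=O)O
F6 | step 15 | tert-butyldimethylsilyl (Z)-enol ether of 28 | c1ccccc1/C=C/C(CC)=C/C(CC)=C/[C@@H](C)C1(OCCO1)[C@H](C)/C=C(\O[Si](C)(C)C(C)(C)C)C(Br)(Br)CC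
F7 | step 13 | (2R)-2-{2-[(2R,3E,5E,7E)-4,6-diethyl-8-phenylocta-3,5,7-trien-2-yl]-1,3-dioxolan-2-yl}heptan-4-ol (both C4 epimers) | c1ccccc1/C=C/C(CC)=C/C(CC)=C/[C@@H](C)C1(OCCO1)[C@H](C)CC(O)CCC
F8 | step 13 | (2R)-2-{2-[(2R,3E,5E,7E)-4,6-diethyl-8-phenylocta-3,5,7-trien-2-yl]-1,3-dioxolan-2-yl}heptan-4-one | c1ccccc1/C=C/C(CC)=C/C(CC)=C/[C@@H](C)C1(OCCO1)[C@H](C)CC(=O)CCC
F9 | step 13 | (6R)-3-bromo-6-{2-[(2R,3E,5E,7E)-4,6-diethyl-8-phenylocta-3,5,7-trien-2-yl]-1,3-dioxolan-2-yl}heptan-4-one (both C3 epimers) | c1ccccc1/C=C/C(CC)=C/C(CC)=C/[C@@H](C)C1(OCCO1)[C@H](C)CC(=O)C(Br)CC
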